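## Structural features

The target is a trans-fused decalin of the eudesmane type. Ring A is C1–C2–C3–C4–C5–C10 and ring B is C5–C6–C7–C8–C9–C10, sharing the C5–C10 bond; the C14 methyl sits on quaternary C10 and the C15 methyl on carbinol carbon C4. All seven stereocentres are contiguous (C1–C10–C5, with C4 on C5, then C6–C7–C8). The 1β-OH, 6α-OH, 7β side chain and 8α-OAc are equatorial, while C4 carries an equatorial hydroxyl and an axial methyl that is 1,3-diaxial to the axial C14 methyl. The C7 side chain is a methyl 2-substituted acrylate (C11=C13, C12 ester). Fragile points are the acrylate (Michael acceptor), the free O6 γ to the C12 ester (lactonisation under base), the single acetate on O8 between free secondary hydroxyls (migration, hydrolysis) and the tertiary C4 alcohol (dehydration). The real difficulty is telling three secondary oxygens apart, placing the 4β-methyl against the C10 methyl, and setting the all-equatorial C6–C7–C8 triad beside a hindered ring fusion. The key step exploits two features of ring B: C10 (bearing C14 and the C1 carbon) and C5 (bearing H and the C4 carbon) are adjacent with the C1 and C4 arms trans, and C6 and C8 are oxygenated in a 1,3-relation. That is the imprint of a 1,3-dioxygenated butadiene (C6–C9) added across an E 2-methyl-4-oxo-enoate (C10=C5).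

## Logic of the disconnections

25 to 24: the O1–Si and O6–Si bonds are cut. Both secondary hydroxyls stay masked to the end so that only O8 is acylated and O6 cannot attack C12. The forward step must remove silicon without base, sparing acetate and acrylate.

24 to 23: the C11–C12 bond and the ester C–O bond are cut; the acrylate becomes a terminal alkyne C11≡C13. The most fragile group is replaced by one inert to hydride, base and phosphine reagents. The forward step must add H and CO2Me with branched regiochemistry while O6 is blocked.

23 to 22: the C8–OAc bond is cut with inversion. Hydride can reach C8 only from the α face, so reduction gives the 8β-alcohol; displacement by acetate then sets the equatorial ester and acylates O8 alone. Substitution must outrun elimination.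

22 to 20: the C8–H bond and the alkyne C–Si bond are cut, returning to the C8 ketone that the diene leaves behind. One hydride face is required.

20 to 19 to 17: the two O–Si bonds and the C6–O bond (through C6–B) are cut, returning to a flat enone. Conjugate addition must come from the α face at C6, and protonation at C7 must be axial.

17 to 15 plus 16, and 15 to 14: the C7–C11 bond and the C7–I bond are cut. The two-carbon unit comes from a simple alkyne; only the α position of the enone may be functionalised.

14 to 13: the C8=O/C6=C7 enone is traced to a silyl enol ether with an allylic C6 methoxy group, the retron of a 1-methoxy-3-silyloxy diene. Unveiling must not dehydrate the C4 alcohol.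

13 to 12 to 11: the C1–H bond and the C2–H/C3–H bonds are cut. The hydride must enter C1 from the α face, and the alkene reduction must leave the enol ether alone.

11 to 10: the C2=C3 bond is cut by retro-metathesis, reducing ring A to two vinyl groups. The forward step must accept a vinyl ketone and a hindered tertiary allylic alcohol.

10 to 8 to 6: the C1–C2 bond (vinyl on the lactone carbonyl) and the C3–C4 bond (vinyl on the ketone) are cut; the C1–O4 lactone is temporary. The ketone of 6 is its most electrophilic site, so reacting it first removes the acidity of C5–H and sets C4; the lactone then lets the hindered C1 carboxyl take exactly one nucleophile. Attack must occur on the ketone face anti to C10 without enolisation.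

6 to 3 plus 5: the C9–C10 and C5–C6 bonds are cut, opening ring B. This removes the quaternary centre, the trans C1/C4 relation and the 1,3-oxygen pattern in one operation. The forward step must control regiochemistry and one enantioface.

3 to 1 plus 2, and 5 to 4: the C10=C5 bond and the O–Si bond are cut, reaching commercial materials. The olefination must deliver the E isomer.

## Other disconnections considered

Alternative 1: The cut is C5–C10 together with the C4–O bond. In the forward step aqueous acid opens the 1,10-epoxide of the ten-membered epoxy-alkene A1 at C10, C5 of the E alkene attacks across the ring, and water captures C4 to give A2, the 6-O-triethylsilyl ether of the target.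
- In favour: the trans fusion and the C1, C10 and C5 configurations would follow from the chair–chair folding of A1, both rings form in one late operation, and A2 is one deprotection from the target. On setting the ring fusion and ring A in a single step this alternative is the better of the two.
- Against: A1 is a stereodefined medium ring with an E alkene, a trans epoxide, three contiguous stereocentres and the acrylate, and its supply is the real problem. The C4 cation can lose a proton instead of taking water, the face of water capture is not enforced, and aqueous acid may strip the silyl ether and let O6 lactonise.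
- Comparison: the cationic cascade is less controllable than a catalysed concerted cycloaddition; the endgame is shorter, but overall step economy is expected to be worse once A1 is counted. Protecting-group load is equal.

Alternative 2: The cut is C7–C8. Me2AlCl would promote a carbonyl-ene closure of aldehyde A3, in which C7 of the trisubstituted alkene adds to the C8 aldehyde while a methyl hydrogen passes to oxygen, giving A4 with ring B closed and the C11=C13 alkene formed.
- In favour: a chair transition state places O6, the isopropenyl group and the new O8 all equatorial, so C7 and C8 would arise directly in the target's relative configuration. Here the alternative is better than the chosen plan, which needs reduction, inversion and a controlled protonation. A4 also has O8 as its only free hydroxyl, so acetylation is trivial, again a point in its favour.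
- Against: A4 carries an isopropenyl group, so C12 must be oxidised from methyl to ester late (allylic oxidation, further oxidation, esterification) beside silyl ethers and an acetate. A3 needs ring A with C1, C4, C5, C10 and C6 already set, a long linear prelude; the allylic silyloxy group may ionise under the Lewis acid.
- Comparison: both key steps are ordered pericyclic processes, but the cycloaddition is intermolecular and convergent and forms two bonds and the quaternary centre, whereas the ene step forms one bond late. Overall step count is expected to be higher for the alternative.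

Alternative 3: The cut is C4–C5. A chelating Lewis acid (Al(OtBu)3 or Sc(OTf)3) would induce an α-ketol rearrangement of the five-ring ketol A5, in which alkenyl C5 migrates from carbinol C3 to the acetyl carbon C4, giving the ring-expanded dione A6.
- In favour: the bicyclic core of A5 is accessible in enantioenriched form by amine-catalysed annulation, so the absolute configuration at C10 rests on firmer precedent than the cycloaddition chosen here; on this point the alternative is the better one. The tertiary C4 carbinol with its methyl is formed in the rearrangement itself.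
- Against: A6 has a superfluous C3 ketone to remove, and ring B carries a C7 carbonyl and a C5=C6 alkene, whereas the target needs oxygen at C6 and C8 and carbon at C7. Nearly all of ring B would have to be refunctionalised. The rearrangement is reversible, migration of C2 can compete, and the C4 configuration depends on chelate geometry.
- Comparison: the chosen cycloaddition delivers ring B with oxygen already at C6 and C8 and C7 ready for C–C coupling; step economy is clearly worse for the alternative.

Key step: step 3

Remarks on the chemistry:
- Positions keep the target numbering C1–C15 in every intermediate; β is the face of the C14 methyl on C10, α the opposite face.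
- The diene carries a tert-butyldimethylsilyl group instead of trimethylsilyl. A trimethylsilyl enol ether could pass silicon to triflimide, starting an achiral silyl-cation cycle, and would not survive steps 4 to 8.
- The sense of induction in step 3 is not verified for this substrate. The catalyst is made from whichever antipode of diphenylprolinol delivers the drawn enantiomer of 6.

## Route

Step 1
Reactants: 1 methyl pyruvate; 2 1-(triphenylphosphoranylidene)propan-2-one
Product: 3 methyl (E)-2-methyl-4-oxopent-2-enoate (fragment 1)
Conditions: PhMe, 80 °C; then I2 (5 mol%), visible light, rt; distillation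
Reagents that add atoms: none
Why: Wittig olefination of the activated ketone of 1 by the stabilised ylide 2 forms C10=C5; iodine-catalysed reversible addition should equilibrate the mixture to the E isomer, in which acetyl and ester are trans.

Step 2
Reactants: 4 (E)-4-methoxybut-3-en-2-one
Product: 5 (E)-1-methoxy-3-(tert-butyldimethylsilyloxy)buta-1,3-diene (fragment 2)
Conditions: TBSOTf, Et3N, Et2O, 0 °C → rt
Reagents that add atoms: tert-butyldimethylsilyl triflate, CC(C)(C)[Si](C)(C)OS(=O)(=O)C(F)(F)F
Why: Soft enolisation of the methyl ketone and O-silylation give the 2-silyloxy diene; the E enol ether geometry is untouched.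

Step 3
Reactants: 3 methyl (E)-2-methyl-4-oxopent-2-enoate; 5 (E)-1-methoxy-3-(tert-butyldimethylsilyloxy)buta-1,3-diene
Product: 6 methyl (1R,5R,6S)-6-acetyl-3-(tert-butyldimethylsilyloxy)-5-methoxy-1-methylcyclohex-3-ene-1-carboxylate (ring B cycloadduct)
Conditions: 3,3-diphenyl-1-(o-tolyl)tetrahydro-1H,3H-pyrrolo[1,2-c][1,3,2]oxazaborole (20 mol%, using the enantiomer that gives the drawn configuration), Tf2NH (18 mol%), CH2Cl2, −78 → −40 °C
Reagents that add atoms: none
Why: The N-protonated oxazaborolidine binds the C4 ketone of 3, the more basic of its two carbonyls, with C5–H held against the ring oxygen; this lowers the LUMO and makes C10 the electrophilic terminus. The [4+2] addition is concerted but asynchronous: the unsubstituted terminus C9 of 5 bonds first to C10 and C6 then closes onto C5 (a stepwise Michael/ring-closure extreme would give the same adduct). The closest known reactions are oxazaborolidinium-catalysed Diels–Alder additions of 2-silyloxy dienes to enones, quinones and acrylates, and Lewis-acid-promoted additions of 1-methoxy-3-silyloxy dienes to β-acyl acrylates under ketone control. Ring B closes as a six-membered carbocycle by suprafacial [4π+2π] addition across C10=C5 and emerges as a cyclohexene holding C8 as its silyl enol ether. C10 and C5 are fixed relative to each other by the E geometry of 3 (ester and acetyl trans, C14 methyl cis to acetyl), and their absolute sense by the catalyst, which must leave the C10-Re/C5-Re face open to the diene. C6 follows from the endo position of the bound acetyl (methoxy cis to acetyl) and is erased in step 9. The step needs C9–C10 regiochemistry and one enantioface: ketone rather than ester coordination secures the first, the aryl groups of the catalyst the second. The bulky silyl group of 5 keeps silicon from passing to triflimide.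

Step 4
Reactants: 6 ring B cycloadduct
Product: 8 trans-fused (4R)-4-methyl-4-vinyl γ-lactone (C1 carbonyl bonded to O4), via tertiary alkoxide ester 7 (not isolated)
Conditions: CH2=CHMgBr, CeCl3, THF, −78 °C → rt
Reagents that add atoms: vinylmagnesium bromide, C=C[Mg]Br
Why: Organocerium 1,2-addition to the methyl ketone (the ester on quaternary C10 is inert); the low basicity avoids enolisation toward C5 and loss of methoxide. Felkin–Anh control with quaternary C10 anti to the nucleophile, reinforced by chelation of the carbonyl oxygen with the cis C6 methoxy group, should give the (4R) carbinol (O4 α and C15 β in the later decalin); on warming the alkoxide lactonises onto the C1 ester.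

Step 5
Reactants: 8 vinyl γ-lactone
Product: 10 C1 vinyl ketone bearing the (4R) vinyl carbinol (hydroxy dienone), via vinyl lactol 9 (not isolated)
Conditions: CH2=CHMgBr (1.2 equiv), THF, −78 °C; AcOH quench at −78 °C
Reagents that add atoms: vinylmagnesium bromide, C=C[Mg]Br
Why: Single Grignard addition to a lactone: the magnesium hemiketalate persists at −78 °C and opens to the vinyl ketone only after the cold quench, so a second addition is avoided; the product equilibrates with lactol 9.

Step 6
Reactants: 10 hydroxy dienone
Product: 11 ring A enone (C1 ketone, C2=C3, 4α-OH) trans-fused to the ring B silyl enol ether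
Conditions: second-generation Grubbs catalyst RuCl2(=CHPh)(H2IMes)(PCy3) (5 mol%), CH2Cl2, 40 °C
Reagents that add atoms: none
Why: Ring-closing metathesis joins the two terminal vinyl groups as the cis C2=C3 bond of a six-membered ring and expels ethene; the open hydroxy enone tautomer is the reacting form. No stereocentre is formed, and the fusion is trans because the C1 and C4 arms are trans on ring B.

Step 7
Reactants: 11 ring A enone
Product: 12 saturated C1 ketone
Conditions: H2 (1 atm), 5% Pd/C, EtOAc, rt
Reagents that add atoms: none
Why: Heterogeneous hydrogenation of the unhindered disubstituted enone alkene; the trisubstituted, oxygen-bearing C7=C8 enol ether should be reduced far more slowly.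

Step 8
Reactants: 12 saturated C1 ketone
Product: 13 1β,4α-diol with ring B silyl enol ether
Conditions: NaBH4, MeOH, 0 °C
Reagents that add atoms: none
Why: Borohydride reduction; hydride approaches C1 from the α face (axial attack), away from the vicinal axial C14 methyl, giving the equatorial 1β-alcohol as in angularly methylated 1-decalones.

Step 9
Reactants: 13 1β,4α-diol silyl enol ether
Product: 14 1β,4α-dihydroxy-6-en-8-one
Conditions: 1 M HCl, THF, 0 °C → rt
Reagents that add atoms: none
Why: Acid hydrolysis of the silyl enol ether with β-elimination of methanol (the pseudo-axial 6β-methoxy group is aligned for loss) gives the C8 ketone conjugated with C6=C7; the C6 stereocentre of the cycloadduct disappears here.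

Step 10
Reactants: 14 1β,4α-dihydroxy-6-en-8-one
Product: 15 7-iodo enone
Conditions: I2, pyridine, DMAP (cat.), CH2Cl2, 0 °C → rt
Reagents that add atoms: iodine, II
Why: α-Iodination of an enone by pyridine conjugate addition, enolate iodination and elimination; only C7 can be functionalised this way.

Step 11
Reactants: 15 7-iodo enone; 16 trimethylsilylacetylene
Product: 17 7-(trimethylsilylethynyl) enone
Conditions: PdCl2(PPh3)2 (5 mol%), CuI (10 mol%), i-Pr2NH, THF, rt
Reagents that add atoms: none
Why: Sonogashira coupling of a 2-iodoenone (oxidative addition at zerovalent palladium, transmetallation from the copper acetylide) forms C7–C11; free hydroxyls are tolerated.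

Step 12
Reactants: 17 7-(trimethylsilylethynyl) enone
Product: 19 6α-hydroxy-7β-(trimethylsilylethynyl)-8-ketone, via C6 pinacol boronate 18 (not isolated)
Conditions: B2pin2, CuCl (5 mol%), Xantphos (5 mol%), NaOt-Bu (10 mol%), MeOH (2 equiv), THF, 0 °C → rt; then NaBO3·4H2O, THF/H2O, rt
Reagents that add atoms: sodium perborate, [Na+].[O-]OB=O (oxygen on C6); bis(pinacolato)diboron, CC1(C)OB(OC1(C)C)B1OC(C)(C)C(C)(C)O1 (boron of 18 only)
Why: Copper-catalysed conjugate borylation: the copper boryl adds to C6 from the α face because the β face is screened by the axial C14 and C15 methyls. Axial (α) protonation of the enolate at C7 places the alkynyl group equatorial (β), and perborate oxidises C–B to C–O with retention to give the 6α-alcohol.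

Step 13
Reactants: 19 6α-hydroxy ketone
Product: 20 1,6-bis(tert-butyldimethylsilyl) ether of the C8 ketone
Conditions: TBSOTf (2.4 equiv), 2,6-lutidine, CH2Cl2, −78 → 0 °C
Reagents that add atoms: tert-butyldimethylsilyl triflate, CC(C)(C)[Si](C)(C)OS(=O)(=O)C(F)(F)F
Why: Silyl triflate silylation of both secondary hydroxyls at low temperature; the hindered tertiary C4 hydroxyl should be left, and any silylation there would be undone in step 17.

Step 14
Reactants: 20 bis(silyl ether) ketone
Product: 22 8β-alcohol with terminal alkyne, via silylalkyne 8β-alcohol 21 (not isolated)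
Conditions: LiBH(s-Bu)3, THF, −78 °C; then MeOH, aq NaOH, H2O2, 0 °C → rt
Reagents that add atoms: none
Why: The bulky hydride attacks the C8 ketone from the α face (equatorial attack; the β face is blocked by the syn-axial C14 methyl) to give the axial 8β-alcohol. The alkaline methanolic peroxide work-up oxidises the borane residue and cleaves the alkynyl C–Si bond.

Step 15
Reactants: 22 8β-alcohol
Product: 23 8α-acetate
Conditions: PPh3, DIAD, AcOH, PhMe, 0 °C → rt
Reagents that add atoms: acetic acid, CC(=O)O
Why: Mitsunobu reaction: the axial oxyphosphonium ion at C8 is displaced by acetate with inversion, giving the equatorial 8α-acetate; the tertiary C4 hydroxyl does not react.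

Step 16
Reactants: 23 8α-acetate
Product: 24 1,6-bis(tert-butyldimethylsilyl) ether of the target
Conditions: Pd(OAc)2 (5 mol%), 2-(diphenylphosphino)pyridine (25 mol%), MsOH (15 mol%), CO (10 atm), MeOH/THF, 45 °C
Reagents that add atoms: carbon monoxide, [C-]#[O+]; methanol, CO
Why: Palladium-catalysed Markovnikov methoxycarbonylation of a terminal alkyne with the pyridylphosphine/acid system places the ester carbon on internal C11, giving the 2-substituted acrylate. O6 is silylated so it cannot capture the acylpalladium intermediate, and the excess of ligand over acid buffers the medium.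

Step 17
Reactants: 24 bis(silyl ether) of the target
Product: 25 CNP0272656.1
Conditions: HF·pyridine, pyridine/THF, 0 °C → rt
Reagents that add atoms: none
Why: Buffered hydrogen fluoride cleaves both silyl ethers; no alkoxide is generated, so the acetate should not migrate and O6 should not lactonise onto C12.

## Compound list

1 | methyl pyruvate (methyl 2-oxopropanoate) | CC(=O)C(=O)OC | starting material
2 | 1-(triphenylphosphoranylidene)propan-2-one | CC(=O)C=P(c1ccccc1)(c1ccccc1)c1ccccc1 | starting material
3 | methyl (E)-2-methyl-4-oxopent-2-enoate (fragment 1; C10=C5 with C1 ester, C14 methyl and C4 acetyl) | CC(=O)/C=C(\C)C(=O)OC | intermediate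
4 | (E)-4-methoxybut-3-en-2-one | CO/C=C/C(C)=O | starting material
5 | (E)-1-methoxy-3-(tert-butyldimethylsilyloxy)buta-1,3-diene (fragment 2; C6–C9) | CO/C=C/C(=C)O[Si](C)(C)C(C)(C)C | intermediate
6 | methyl (1R,5R,6S)-6-acetyl-3-(tert-butyldimethylsilyloxy)-5-methoxy-1-methylcyclohex-3-ene-1-carboxylate (acetyl trans to ester, methoxy cis to acetyl) | COC(=O)[C@]1(C)CC(O[Si](C)(C)C(C)(C)C)=C[C@@H](OC)[C@H]1C(C)=O | intermediate
7 | methyl (1R,5R,6S)-3-(tert-butyldimethylsilyloxy)-6-[(2R)-2-hydroxybut-3-en-2-yl]-5-methoxy-1-methylcyclohex-3-ene-1-carboxylate, formed as its alkoxide | COC(=O)[C@]1(C)CC(O[Si](C)(C)C(C)(C)C)=C[C@@H](OC)[C@H]1[C@](C)(O)C=C | intermediate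
8 | (3R,3aS,4R,7aR)-6-(tert-butyldimethylsilyloxy)-4-methoxy-3,7a-dimethyl-3-vinyl-3a,4,7,7a-tetrahydroisobenzofuran-1(3H)-one (trans-fused γ-lactone C1(=O)–O–C4) | C=C[C@@]1(C)OC(=O)[C@]2(C)CC(O[Si](C)(C)C(C)(C)C)=C[C@@H](OC)[C@@H]12 | intermediate
9 | 1-vinyl lactol of 8 (hemiketal at C1, either configuration there) | C=C[C@@]1(C)OC(O)(C=C)[C@]2(C)CC(O[Si](C)(C)C(C)(C)C)=C[C@@H](OC)[C@@H]12 | intermediate
10 | hydroxy dienone: ring B of 6 with a propenoyl group (C1 ketone, C2=CH2) on C10 and a (2R)-2-hydroxybut-3-en-2-yl group (C4, C3=CH2) on C5 | C=CC(=O)[C@]1(C)CC(O[Si](C)(C)C(C)(C)C)=C[C@@H](OC)[C@H]1[C@](C)(O)C=C | intermediate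
11 | trans-fused bicyclic enone: C1 ketone, C2=C3, 4α-hydroxy-4β-methyl, 5α-H, 6β-methoxy, C7=C8 with 8-(tert-butyldimethylsilyloxy), 10β-methyl | CO[C@@H]1C=C(O[Si](C)(C)C(C)(C)C)C[C@@]2(C)C(=O)C=C[C@@](C)(O)[C@H]12 | intermediate
12 | 2,3-dihydro derivative of 11 (saturated C1 ketone) | CO[C@@H]1C=C(O[Si](C)(C)C(C)(C)C)C[C@@]2(C)C(=O)CC[C@@](C)(O)[C@H]12 | intermediate
13 | 1β,4α-dihydroxy-6β-methoxy-4β,10β-dimethyl trans-decalin with C7=C8 tert-butyldimethylsilyl enol ether | CO[C@@H]1C=C(O[Si](C)(C)C(C)(C)C)C[C@@]2(C)[C@H](O)CC[C@@](C)(O)[C@H]12 | intermediate
14 | 1β,4α-dihydroxy-4β,10β-dimethyl-5α-H trans-fused bicyclic enone (C8 ketone, C6=C7) | O=C1C=C[C@@H]2[C@@](C)(C1)[C@H](O)CC[C@@]2(C)O | intermediate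
15 | 7-iodo derivative of 14 | O=C1C(I)=C[C@@H]2[C@@](C)(C1)[C@H](O)CC[C@@]2(C)O | intermediate
16 | trimethylsilylacetylene | C#C[Si](C)(C)C | starting material
17 | 7-(trimethylsilylethynyl) derivative of 14 | O=C1C(C#C[Si](C)(C)C)=C[C@@H]2[C@@](C)(C1)[C@H](O)CC[C@@]2(C)O | intermediate
18 | 6α-(pinacolboryl)-7β-(trimethylsilylethynyl)-1β,4α-dihydroxy-8-ketone | C[Si](C)(C)C#C[C@H]1[C@H](B3OC(C)(C)C(C)(C)O3)[C@@H]2[C@@](C)(CC1=O)[C@H](O)CC[C@@]2(C)O | intermediate
19 | 1β,4α,6α-trihydroxy-7β-(trimethylsilylethynyl)-8-ketone | C[Si](C)(C)C#C[C@H]1[C@H](O)[C@@H]2[C@@](C)(CC1=O)[C@H](O)CC[C@@]2(C)O | intermediate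
20 | 1β,6α-bis(tert-butyldimethylsilyloxy)-4α-hydroxy-7β-(trimethylsilylethynyl)-8-ketone | C[Si](C)(C)C#C[C@H]1[C@H](O[Si](C)(C)C(C)(C)C)[C@@H]2[C@@](C)(CC1=O)[C@H](O[Si](C)(C)C(C)(C)C)CC[C@@]2(C)O | intermediate
21 | 8β-alcohol of 20 (silylalkyne retained) | C[Si](C)(C)C#C[C@H]1[C@H](O[Si](C)(C)C(C)(C)C)[C@@H]2[C@@](C)(C[C@H]1O)[C@H](O[Si](C)(C)C(C)(C)C)CC[C@@]2(C)O | intermediate
22 | 1β,6α-bis(tert-butyldimethylsilyloxy)-7β-ethynyl-4α,8β-diol | C#C[C@H]1[C@H](O[Si](C)(C)C(C)(C)C)[C@@H]2[C@@](C)(C[C@H]1O)[C@H](O[Si](C)(C)C(C)(C)C)CC[C@@]2(C)O | intermediate
23 | 8α-acetoxy-1β,6α-bis(tert-butyldimethylsilyloxy)-7β-ethynyl-4α-ol | C#C[C@H]1[C@H](O[Si](C)(C)C(C)(C)C)[C@@H]2[C@@](C)(C[C@@H]1OC(C)=O)[C@H](O[Si](C)(C)C(C)(C)C)CC[C@@]2(C)O | intermediate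
24 | 1,6-bis(tert-butyldimethylsilyl) ether of the target | C=C(C(=O)OC)[C@H]1[C@H](O[Si](C)(C)C(C)(C)C)[C@@H]2[C@@](C)(C[C@@H]1OC(C)=O)[C@H](O[Si](C)(C)C(C)(C)C)CC[C@@]2(C)O | intermediate
25 | CNP0272656.1, methyl (1R,4R,5S,6S,7S,8S,10R)-8-acetoxy-1,4,6-trihydroxyeudesm-11(13)-en-12-oate | C=C(C(=O)OC)[C@H]1[C@H](O)[C@@H]2[C@@](C)(C[C@@H]1OC(C)=O)[C@H](O)CC[C@@]2(C)O | target

## Step count and least certain steps

Total step count: 17. Longest linear sequence: 16 steps (steps 1 and 3 to 17, from 1); step 2 is a one-step side branch.

Step 3 (key step). The likely failure is weak facial discrimination or a racemic background cycle. The β-carbon C10 is fully substituted, so the catalysed path is slow; the ester may compete for the boron; and enantioselective catalysis on this dienophile class is untested. The strong acid may also destroy the diene, or a Michael addition may stop short of ring closure. Fallback: starting from 3 and 5, the achiral Lewis acid Me2AlCl promotes the same ketone-directed cycloaddition to the racemate. Preparative chromatography on a chiral stationary phase separates 6 from its mirror image, the (1S,5S,6R) adduct F1, and the route resumes at 6.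

Step 4. The vinyl reagent may enolise the ketone toward C5, with loss of the C6 methoxide, facial control at C4 may be incomplete, or lactonisation may lag. The cause is a β-methoxy ketone beside a quaternary centre. Fallback: starting from 6, the slimmer and less basic acetylide (HC≡CMgBr, CeCl3, THF, −78 °C → rt) adds under the same Felkin/chelate control and lactonises to the ethynyl lactone F2. Semi-hydrogenation (H2, Pd on CaCO3 poisoned with Pb(OAc)2, quinoline) returns to 8.

Step 12. Epimerisation at C7 is the main concern, because a slim alkynyl group has only a small equatorial preference. Propargyl-to-allenyl isomerisation and retro-aldol or β-elimination of the β-hydroxy ketone in the basic oxidation medium are also possible. Fallback: starting from 18, isolated instead of being oxidised in the flask, LiBH(s-Bu)3 reduces the C8 ketone at −78 °C before any basic treatment. Alkaline peroxide then oxidises the C–B bond and removes the alkynyl silyl group to give the 1β,4α,6α,8β-tetraol F3. Mitsunobu acetylation (PPh3, DIAD, AcOH), which can displace only the axial C8 hydroxyl, gives the 8α-acetate triol F4, and TBSOTf/2,6-lutidine silylates O1 and O6 to rejoin the route at 23.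

Step 15. Anti-periplanar elimination of the axial oxyphosphonium group with the axial, propargylic C7–H may compete with substitution, and acetic acid is a weak pronucleophile. Fallback: starting from 20, electron-transfer reduction (SmI2, H2O, Et3N, THF) proceeds through a ketyl and should favour the more stable equatorial alcohol, giving the 8α-alcohol F5. K2CO3/MeOH cleaves the alkynyl silane to the terminal alkyne F6, and Ac2O/pyridine/DMAP acetylates its only free secondary hydroxyl to reach 23.

Step 16. Branching next to the alkyne may divert part of the material to the linear ester, and acid may remove the C6 silyl ether so that O6 traps the acylpalladium intermediate as a lactone. Fallback: starting from 23, Markovnikov hydration (Ph3PAuNTf2 cat., wet dioxane) gives the C11 methyl ketone F7. Kinetic enolisation at the methyl group (KN(SiMe3)2, PhNTf2, THF, −78 °C) gives the enol triflate F8, and carbonylation (Pd(PPh3)4, CO, MeOH, Et3N) delivers 24.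

## Further compounds

F1 | step 3 | methyl (1S,5S,6R)-6-acetyl-3-(tert-butyldimethylsilyloxy)-5-methoxy-1-methylcyclohex-3-ene-1-carboxylate (mirror image of 6) | COC(=O)[C@@]1(C)CC(O[Si](C)(C)C(C)(C)C)=C[C@H](OC)[C@@H]1C(C)=O
F2 | step 4 | (3S,3aS,4R,7aR)-6-(tert-butyldimethylsilyloxy)-3-ethynyl-4-methoxy-3,7a-dimethyl-3a,4,7,7a-tetrahydroisobenzofuran-1(3H)-one | C#C[C@@]1(C)OC(=O)[C@]2(C)CC(O[Si](C)(C)C(C)(C)C)=C[C@@H](OC)[C@@H]12
F3 | step 12 | 7β-ethynyl-1β,4α,6α,8β-tetraol (4β,10β-dimethyl trans-decalin) | C#C[C@H]1[C@H](O)[C@@H]2[C@@](C)(C[C@H]1O)[C@H](O)CC[C@@]2(C)O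
F4 | step 12 | 8α-acetoxy-7β-ethynyl-1β,4α,6α-triol | C#C[C@H]1[C@H](O)[C@@H]2[C@@](C)(C[C@@H]1OC(C)=O)[C@H](O)CC[C@@]2(C)O
F5 | step 15 | 1β,6α-bis(tert-butyldimethylsilyloxy)-7β-(trimethylsilylethynyl)-4α,8α-diol | C[Si](C)(C)C#C[C@H]1[C@H](O[Si](C)(C)C(C)(C)C)[C@@H]2[C@@](C)(C[C@@H]1O)[C@H](O[Si](C)(C)C(C)(C)C)CC[C@@]2(C)O
F6 | step 15 | 1β,6α-bis(tert-butyldimethylsilyloxy)-7β-ethynyl-4α,8α-diol | C#C[C@H]1[C@H](O[Si](C)(C)C(C)(C)C)[C@@H]2[C@@](C)(C[C@@H]1O)[C@H](O[Si](C)(C)C(C)(C)C)CC[C@@]2(C)O
F7 | step 16 | 7β-acetyl-8α-acetoxy-1β,6α-bis(tert-butyldimethylsilyloxy)-4α-ol | CC(=O)[C@H]1[C@H](O[Si](C)(C)C(C)(C)C)[C@@H]2[C@@](C)(C[C@@H]1OC(C)=O)[C@H](O[Si](C)(C)C(C)(C)C)CC[C@@]2(C)O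
F8 | step 16 | 8α-acetoxy-1β,6α-bis(tert-butyldimethylsilyloxy)-7β-[1-(trifluoromethanesulfonyloxy)vinyl]-4α-ol | C=C(OS(=O)(=O)C(F)(F)F)[C@H]1[C@H](O[Si](C)(C)C(C)(C)C)[C@@H]2[C@@](C)(C[C@@H]1OC(C)=O)[C@H](O[Si](C)(C)C(C)(C)C)CC[C@@]2(C)O
A1 | alternative 1 | methyl 8α-acetoxy-1,10-epoxy-6α-(triethylsilyloxy)germacra-4(E),11(13)-dien-12-oate (trans epoxide) | C=C(C(=O)OC)[C@H]1[C@H](O[Si](CC)(CC)CC)/C=C(C)/CC[C@H]2O[C@]2(C)C[C@@H]1OC(C)=O
A2 | alternative 1 | 6-O-triethylsilyl ether of the target | C=C(C(=O)OC)[C@H]1[C@H](O[Si](CC)(CC)CC)[C@@H]2[C@@](C)(C[C@@H]1OC(C)=O)[C@H](O)CC[C@@]2(C)O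
A3 | alternative 2 | ring A aldehyde: C10 carries CH2CHO (C9, C8), C5 carries CH(OSiEt3)–CH=C(CH3)2 (C6, C7, C11); 1β- and 4α-triethylsilyl ethers | CC(C)=C[C@H](O[Si](CC)(CC)CC)[C@@H]1[C@@](C)(CC=O)[C@H](O[Si](CC)(CC)CC)CC[C@@]1(C)O[Si](CC)(CC)CC
A4 | alternative 2 | 8α-hydroxy-7β-isopropenyl decalin, 1,4,6-tris(triethylsilyl) ether | C=C(C)[C@H]1[C@H](O[Si](CC)(CC)CC)[C@@H]2[C@@](C)(C[C@@H]1O)[C@H](O[Si](CC)(CC)CC)CC[C@@]2(C)O[Si](CC)(CC)CC
A5 | alternative 3 | five-ring α-ketol: 3-acetyl-3-hydroxy hydrindenone with C1 tert-butyldimethylsilyl ether, C10 methyl, C5=C6–C7=O enone (C3 configuration left open) | CC(=O)C1(O)C[C@@H](O[Si](C)(C)C(C)(C)C)[C@]2(C)CCC(=O)C=C12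
A6 | alternative 3 | ring-expanded octalin-3,7-dione with C4 hydroxyl and methyl, C1 tert-butyldimethylsilyl ether | C[C@@]1(O)C(=O)C[C@@H](O[Si](C)(C)C(C)(C)C)[C@]2(C)CCC(=O)C=C12
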